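## Retrosynthetic overview

1. The butenolide ring is bought intact (4-bromofuran-2(5H)-one) and joined last by Stille coupling to an (E,E)-dienylstannane alcohol.
2. That stannyl dienol comes from a Horner–Wadsworth–Emmons reaction of an α-alkylated phosphonoacetate with (E)-3-(tributylstannyl)propenal, which fixes the trisubstituted E-alkene, followed by ester reduction.
3. The phosphonate comes from a bicyclic homoallylic iodide. Its rings A and B are closed together by an enantioselective proton-initiated cation–olefin bicyclisation of an acyclic triene that terminates on a tetrasubstituted vinylsilane. Loss of silicon fixes the ring-B tetrasubstituted alkene, and both stereocentres are set here.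
4. The acyclic triene is built from geranyl bromide and 1-(trimethylsilyl)propyne by nickel-catalysed methylmagnesiation with oxirane trapping, then iodination.
5. Ring order: A and B simultaneously (step 4); the butenolide ring is attached preformed (step 9).

Assumption: the (R)-configured chiral acid of step 4 gives the (4aS,8aS) sense, as recalled for its cyclisation of homofarnesyl ethers to (−)-ambroxide (otherwise the (S)-reagent is used); the er it delivers (expected about 90:10) is raised to a single enantiomer by preparative chiral chromatography of 8, not counted as a step.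

## Route

Step 1
Reactants: 1 geranyl bromide, (2E)-1-bromo-3,7-dimethylocta-2,6-diene; 2 1-(trimethylsilyl)propyne
Product: 4 [(5E)-6,10-dimethylundeca-5,9-dien-1-yn-1-yl]trimethylsilane, via lithiated silylpropyne 3 (not isolated)
Conditions: 2, n-BuLi, THF, −78 → −20 °C; then 1, −78 → 0 °C
Reagents that add atoms: none
Why: Propargylic lithiation of the silylalkyne followed by SN2 alkylation with the primary allylic bromide (silicon keeps attack at the propargyl terminus), leaving the E-alkene of the geranyl unit untouched.

Step 2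
Reactants: 4
Product: 6 (3Z,7E)-4,8,12-trimethyl-3-(trimethylsilyl)trideca-3,7,11-trien-1-ol, via silylalkenylmagnesium bromide 5 (not isolated)
Conditions: MeMgBr (3 equiv), Ni(acac)2 (10 mol %), Me3Al (10 mol %), THF, 23 °C, 24 h; then CuBr·SMe2 (20 mol %), oxirane (6 equiv), −40 → 0 °C; H2O
Reagents that add atoms: methylmagnesium bromide, C[Mg]Br; oxirane, C1CO1
Why: Nickel-catalysed syn carbomagnesiation of a 1-silylalkyne places CH3 on the carbon remote from silicon and magnesium on the silicon-bearing carbon, and copper-catalysed epoxide opening by this alkenyl Grignard adds the hydroxyethyl arm with retention to give the Z-vinylsilane; a minor E-isomer is carried on because both converge in step 4.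

Step 3
Reactants: 6
Product: 7 [(3Z,7E)-1-iodo-4,8,12-trimethyltrideca-3,7,11-trien-3-yl]trimethylsilane
Conditions: PPh3, imidazole, I2, CH2Cl2, 0 °C, dark
Reagents that add atoms: iodine, II
Why: Appel-type iodination of the primary alcohol through the alkoxyphosphonium ion; with I2 added last to PPh3/imidazole no free iodine remains to attack the vinylsilane or the alkenes.

Step 4
Reactants: 7
Product: 8 (4aS,8aS)-1-(2-iodoethyl)-2,5,5,8a-tetramethyl-3,4,4a,5,6,7,8,8a-octahydronaphthalene
Conditions: (R)-2-(2-fluorobenzyloxy)-2'-hydroxy-1,1'-binaphthyl (2.2 equiv), SnCl4 (2.0 equiv), toluene, −78 °C, 72 h; aq NaHCO3 (binaphthol ether recovered)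
Reagents that add atoms: none
Why: Proposed new method: the SnCl4-activated (R)-binaphthol monoether (a Lewis-acid-assisted chiral Brønsted acid) protonates the least hindered, terminal trisubstituted alkene on one enantiotopic face; the tertiary cation is captured by the central E-alkene and then by the silicon-bearing carbon of the tetrasubstituted vinylsilane through a chair–chair transition state (Stork–Eschenmoser antiperiplanar addition, so the E-alkene gives the trans ring fusion with angular CH3 and ring-fusion H anti), and the tertiary β-silyl cation, whose axial C–Si bond lies parallel to the empty p orbital, loses Me3Si+ so the double bond can only appear at the tetrasubstituted ring-B position (an allylsilane from stray proton loss would be protodesilylated to the same alkene); closest known reaction types are the Lewis-acid-assisted chiral Brønsted acid cyclisation of homofarnesyl derivatives to (−)-ambroxide and vinylsilane-terminated cation–olefin cyclisations run with achiral Lewis acids.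

Step 5
Reactants: 8; 9 triethyl phosphonoacetate
Product: 11 ethyl 2-(diethoxyphosphoryl)-4-[(4aS,8aS)-2,5,5,8a-tetramethyl-3,4,4a,5,6,7,8,8a-octahydronaphthalen-1-yl]butanoate, via sodiophosphonoacetate 10 (not isolated)
Conditions: 9 (3 equiv), NaH (2.8 equiv), DMF, 0 °C; then 8, 60 °C
Reagents that add atoms: none
Why: SN2 C-alkylation of the stabilised phosphonoacetate carbanion by the primary iodide, with excess nucleophile suppressing dialkylation; the new α-stereocentre (epimer mixture) is inconsequential because it becomes sp2 in step 7.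

Step 6
Reactants: 12 (E)-1,2-bis(tributylstannyl)ethene
Product: 14 (2E)-3-(tributylstannyl)prop-2-enal, via stannylvinyllithium 13 (not isolated)
Conditions: n-BuLi (1.0 equiv), THF, −78 °C; then DMF, −78 → 0 °C; H2O
Reagents that add atoms: N,N-dimethylformamide, CN(C)C=O
Why: Tin–lithium exchange at one terminus with retention of the E geometry, then formylation of the alkenyllithium by DMF.

Step 7
Reactants: 11; 14
Product: 16 ethyl (2E,4E)-2-{2-[(4aS,8aS)-2,5,5,8a-tetramethyl-3,4,4a,5,6,7,8,8a-octahydronaphthalen-1-yl]ethyl}-5-(tributylstannyl)penta-2,4-dienoate, via phosphonate carbanion 15 (not isolated)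
Conditions: NaH, THF, 0 °C; then 14, 0 → 23 °C
Reagents that add atoms: none
Why: Horner–Wadsworth–Emmons olefination in which reversible addition of the α-alkyl phosphonate anion to the enal funnels to the E-enoate (ester trans to the dienyl chain, the geometry of the target's trisubstituted alkene), while the E-vinylstannane passes through unchanged.

Step 8
Reactants: 16
Product: 17 (2E,4E)-2-{2-[(4aS,8aS)-2,5,5,8a-tetramethyl-3,4,4a,5,6,7,8,8a-octahydronaphthalen-1-yl]ethyl}-5-(tributylstannyl)penta-2,4-dien-1-ol
Conditions: i-Bu2AlH (2.5 equiv), CH2Cl2, −78 °C; aq KNaC4H4O6 (potassium sodium tartrate)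
Reagents that add atoms: none
Why: 1,2-Reduction of the conjugated ester to the allylic alcohol by the aluminium hydride at low temperature, done before the hydride-sensitive butenolide is present; alkene geometries and the C–Sn bond are unaffected.

Step 9
Reactants: 17; 18 4-bromofuran-2(5H)-one
Product: 19 4-[(1E,3E)-4-(hydroxymethyl)-6-[(4aS,8aS)-2,5,5,8a-tetramethyl-3,4,4a,5,6,7,8,8a-octahydronaphthalen-1-yl]hexa-1,3-dien-1-yl]furan-2(5H)-one
Conditions: Pd2(dba)3 (5 mol %), AsPh3 (20 mol %), NMP, 40 °C, dark
Reagents that add atoms: none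
Why: Stille cross-coupling on zerovalent palladium joins the E-alkenylstannane to the β-bromobutenolide with retention at both sp2 carbons under neutral conditions that tolerate the free allylic alcohol and the lactone.

## Compound list

1 | geranyl bromide, (2E)-1-bromo-3,7-dimethylocta-2,6-diene | CC(C)=CCC/C(C)=C/CBr | starting material
2 | 1-(trimethylsilyl)propyne | CC#C[Si](C)(C)C | starting material
3 | 3-(trimethylsilyl)prop-2-yn-1-yllithium | [Li]CC#C[Si](C)(C)C | intermediate
4 | [(5E)-6,10-dimethylundeca-5,9-dien-1-yn-1-yl]trimethylsilane | C[Si](C)(C)C#CCC/C=C(\C)CCC=C(C)C | intermediate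
5 | [(1Z,5E)-2,6,10-trimethyl-1-(trimethylsilyl)undeca-1,5,9-trien-1-yl]magnesium bromide | Br[Mg]/C(=C(\C)CC/C=C(\C)CCC=C(C)C)[Si](C)(C)C | intermediate
6 | (3Z,7E)-4,8,12-trimethyl-3-(trimethylsilyl)trideca-3,7,11-trien-1-ol | OCC/C(=C(\C)CC/C=C(\C)CCC=C(C)C)[Si](C)(C)C | intermediate
7 | [(3Z,7E)-1-iodo-4,8,12-trimethyltrideca-3,7,11-trien-3-yl]trimethylsilane | ICC/C(=C(\C)CC/C=C(\C)CCC=C(C)C)[Si](C)(C)C | intermediate
8 | (4aS,8aS)-1-(2-iodoethyl)-2,5,5,8a-tetramethyl-3,4,4a,5,6,7,8,8a-octahydronaphthalene (trans-fused; angular CH3 and ring-fusion H anti) | CC1=C(CCI)[C@@]2(C)CCCC(C)(C)[C@@H]2CC1 | intermediate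
9 | triethyl phosphonoacetate | CCOC(=O)CP(=O)(OCC)OCC | starting material
10 | sodium salt of triethyl phosphonoacetate (carbanion at C2) | CCOC(=O)[CH-]P(=O)(OCC)OCC.[Na+] | intermediate
11 | ethyl 2-(diethoxyphosphoryl)-4-[(4aS,8aS)-2,5,5,8a-tetramethyl-3,4,4a,5,6,7,8,8a-octahydronaphthalen-1-yl]butanoate (epimer mixture at C2) | CC1=C(CCC(C(=O)OCC)P(=O)(OCC)OCC)[C@@]2(C)CCCC(C)(C)[C@@H]2CC1 | intermediate
12 | (E)-1,2-bis(tributylstannyl)ethene | CCCC[Sn](CCCC)(CCCC)/C=C/[Sn](CCCC)(CCCC)CCCC | starting material
13 | [(E)-2-(tributylstannyl)ethenyl]lithium | [Li]/C=C/[Sn](CCCC)(CCCC)CCCC | intermediate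
14 | (2E)-3-(tributylstannyl)prop-2-enal | O=C/C=C/[Sn](CCCC)(CCCC)CCCC | intermediate
15 | sodium salt of 11 (carbanion at C2 of the butanoate) | CC1=C(CC[C-](C(=O)OCC)P(=O)(OCC)OCC)[C@@]2(C)CCCC(C)(C)[C@@H]2CC1.[Na+] | intermediate
16 | ethyl (2E,4E)-2-{2-[(4aS,8aS)-2,5,5,8a-tetramethyl-3,4,4a,5,6,7,8,8a-octahydronaphthalen-1-yl]ethyl}-5-(tributylstannyl)penta-2,4-dienoate | CC1=C(CC/C(=C\C=C\[Sn](CCCC)(CCCC)CCCC)C(=O)OCC)[C@@]2(C)CCCC(C)(C)[C@@H]2CC1 | intermediate
17 | (2E,4E)-2-{2-[(4aS,8aS)-2,5,5,8a-tetramethyl-3,4,4a,5,6,7,8,8a-octahydronaphthalen-1-yl]ethyl}-5-(tributylstannyl)penta-2,4-dien-1-ol | CC1=C(CC/C(=C\C=C\[Sn](CCCC)(CCCC)CCCC)CO)[C@@]2(C)CCCC(C)(C)[C@@H]2CC1 | intermediate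
18 | 4-bromofuran-2(5H)-one | BrC1=CC(=O)OC1 | starting material
19 | 4-[(1E,3E)-4-(hydroxymethyl)-6-[(4aS,8aS)-2,5,5,8a-tetramethyl-3,4,4a,5,6,7,8,8a-octahydronaphthalen-1-yl]hexa-1,3-dien-1-yl]furan-2(5H)-one | CC1=C(CC/C(=C\C=C\C2=CC(=O)OC2)CO)[C@@]2(C)CCCC(C)(C)[C@@H]2CC1 | target

## Step count and risks

Total steps: 9. Longest linear sequence: 8 (steps 1, 2, 3, 4, 5, 7, 8, 9, from geranyl bromide); step 6 is a one-step side branch.

The three steps most likely to fail:

**Step 4 (the bicyclisation).** The chiral acid may protonate the silicon-bearing alkene carbon (protodesilylation before ring closure), stop after ring A, or give a low er. The fallback sets out from 6 and returns at 8, and uses the hydroxyl group as the terminating nucleophile instead of silicon loss. A confined chiral imidodiphosphorimidate Brønsted acid (5 mol %) in perfluoro-tert-butanol at −40 °C is the catalyst type that converts (3E,7E)-homofarnesol into (−)-ambroxide. Applied to 6 it should close rings A, B and the oxolane in one operation to give 8α,12-epoxy-9α-(trimethylsilyl)-13,14,15,16-tetranorlabdane (the 9-silyl analogue of (−)-ambroxide; 5α-H, 10β-CH3, 8β-CH3) F2. BF3·OEt2 in CH2Cl2 (−78 → 0 °C) then ionises the tertiary C–O bond, and the β-silyl cation collapses in a Peterson-type elimination to 2-[(4aS,8aS)-2,5,5,8a-tetramethyl-3,4,4a,5,6,7,8,8a-octahydronaphthalen-1-yl]ethan-1-ol F3. Iodination of F3 with PPh3, imidazole and I2 gives 8.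

**Step 2 (carbomagnesiation and oxirane trapping).** The hindered, tetrasubstituted α-silylalkenyl Grignard 5 may open oxirane too slowly, with bromohydrin formation competing. The fallback sets out from 4 (through 5) and returns at 6, replacing the sp2–sp3 epoxide opening by an sp2–sp2 coupling and a hydroboration. Grignard 5 is coupled in the same flask with vinyl bromide (Pd(PPh3)4, 5 mol %, THF, 40 °C; Kumada coupling) to give [(3Z,7E)-4,8,12-trimethyltrideca-1,3,7,11-tetraen-3-yl]trimethylsilane F1. 9-BBN then hydroborates only the monosubstituted alkene at its terminal carbon, and NaBO3·4H2O oxidation gives 6.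

**Step 7 (olefination).** The α-branched phosphonate anion may react sluggishly or give an unsatisfactory E/Z ratio at the trisubstituted alkene. The fallback sets out from 8 and returns at 16, bypassing 10, 11 and 15. Iodide 8 alkylates ethyl (triphenylphosphoranylidene)acetate (2.2 equiv, EtOAc, reflux; the second equivalent acts as base by transylidation) to give the α-alkylated stabilised ylide ethyl 4-[(4aS,8aS)-2,5,5,8a-tetramethyl-3,4,4a,5,6,7,8,8a-octahydronaphthalen-1-yl]-2-(triphenylphosphoranylidene)butanoate F4. Its Wittig reaction with 14 (toluene, 80 °C) gives 16 with the high E preference typical of α-alkyl ester ylides.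

## Further compounds

F1 | step 2 | [(3Z,7E)-4,8,12-trimethyltrideca-1,3,7,11-tetraen-3-yl]trimethylsilane | C=C/C(=C(\C)CC/C=C(\C)CCC=C(C)C)[Si](C)(C)C
F2 | step 4 | 8α,12-epoxy-9α-(trimethylsilyl)-13,14,15,16-tetranorlabdane (9-silyl analogue of (−)-ambroxide) | C[C@@]12CC[C@H]3C(C)(C)CCC[C@]3(C)[C@]1(CCO2)[Si](C)(C)C
F3 | step 4 | 2-[(4aS,8aS)-2,5,5,8a-tetramethyl-3,4,4a,5,6,7,8,8a-octahydronaphthalen-1-yl]ethan-1-ol | CC1=C(CCO)[C@@]2(C)CCCC(C)(C)[C@@H]2CC1
F4 | step 7 | ethyl 4-[(4aS,8aS)-2,5,5,8a-tetramethyl-3,4,4a,5,6,7,8,8a-octahydronaphthalen-1-yl]-2-(triphenylphosphoranylidene)butanoate | CC1=C(CCC(C(=O)OCC)=P(c3ccccc3)(c3ccccc3)c3ccccc3)[C@@]2(C)CCCC(C)(C)[C@@H]2CC1
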